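## Analysis of the target

The target is a tetracycle in which a diaryl ketone carbon K links two resorcinol-type benzo rings, A and B, inside a seven-membered ring (K, a1, a2, C7, C8, b1, b2), and an indane five-membered ring (C8, C9, C10, b6, b1) is fused to it along the C8–b1 bond; ring A carries K on a1, C7 on a2 and hydroxyls on a3 and a5, while ring B carries C8 on b1, K on b2, hydroxyls on b3 and b5, and C10 on b6. C7 and C9 each bear a 4-hydroxyphenyl group and C10 a 3,5-dihydroxyphenyl group. The four contiguous methine stereocentres are (7S,8R,9S,10S): the C10 aryl is trans to the C9 aryl, the C9 aryl is trans to the C8–C7 bond, and H7 is trans to H8. C9 and C10 carry no activating group and stay fixed once set, whereas C7–H and C8–H are both ortho-benzylic to the K carbonyl (through ring A and ring B) and are therefore vinylogously acidic and epimerisable. Sensitive features are the eight phenols on electron-rich rings (oxidation, electrophilic attack), the benzylic methines next to them, and the hindered diaryl ketone. The synthesis is hard because C7 is crowded by two ortho substituents of ring A and by C8, because three oxygenated aryl rings of similar reactivity make late electrophilic substitution at b2 unselective, and because a seven-membered ring must be closed next to four stereocentres. The strategy rests on one structural fact: C7 is a single carbon joining a2, C8 and a 4-oxyphenyl group, and both carbons it joins can be made nucleophilic from one ketone (C8 as a dienolate through K and ring B, a2 as an aryl anion), so C7 can be delivered as the carbonyl carbon of an aryl ester.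

## Retrosynthetic reasoning

21 ⇒ 20. Only the eight O–methyl bonds are cut. The phenols are carried as methyl ethers from the first step because the route passes through alkyllithiums, hot hydroxide and strong acid. A single Lewis-acid dealkylation at the end must free all eight without touching the carbon framework.

20 ⇒ 19 ⇒ 18. The C7–H bond is traced back to a C7–OH bond, and the configuration at C7 (and C8) is left to equilibration. Both centres can be deprotonated reversibly through K, so the forward route only has to remove a tertiary, doubly benzylic hydroxyl by hydride transfer and then let base find the all-trans array. This frees the ring-forming step from any need to control C7.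

18 ⇒ 13 + 14 (key disconnection). The a2–C7 and C7–C8 bonds are cut together, which removes C7 with its aryl group as ester 14 and leaves the seco ketone 13 with bromine on a2 and a methylene at C8. The cut is made here because C7 is the only ring carbon whose two ring neighbours can both become carbanions from the same ketone: C8 through dienolate 15, a2 through halogen–metal exchange (16). Cutting at K instead would require a Friedel–Crafts acylation among three equally activated dimethoxyaryl rings. The gain is one ring, two C–C bonds and the last aryl group in one operation on a substrate with only the two robust stereocentres. The forward reaction must deprotonate C8 and not C10, exchange the bromine without touching K, and deliver the ester carbon to both termini.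

13 ⇒ 12 ⇒ 10 + 1. The K–b2 bond is cut to aryl bromide 10 and aldehyde 1 (addition of aryllithium 11, then oxidation of 12). Position b2 could not be acylated selectively once the equally electron-rich C10 aryl ring is present, so its bromine is built into ring B from the start. Ring A is attached only at this point because its own bromine would not survive the earlier steps, and because a second carbonyl on the ring carbon next to C8=O would interfere with the C8 deoxygenation.

10 ⇒ 9 ⇒ 7. Enantiomer 10 is taken from racemic 9 by chromatography on a chiral phase, at the one stage where neither stereocentre has an acidifying neighbour and where the bromine allows the absolute configuration to be assigned. 9 is traced to indanone 7 by placing a carbonyl on C8. The carbonyl is needed for the ring construction and is removed through hydrazone 8 under basic conditions, because a C8 cation would eliminate toward C9 and scramble it.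

7 ⇒ 6. The b6–C10 bond is cut (Nazarov retron). With C8 as a ketone, C10 becomes the electrophilic terminus of a pentadienyl cation and b6, ortho and para to the two methoxy groups, the nucleophilic one. Position b2 is blocked by bromine, so only one closure is possible. C9 is α to the ketone and settles trans to the C10 aryl. No dependable catalytic enantioselective version is established for α-aryl aryl vinyl ketones, which is why the material is made racemic and resolved at 9.

6 ⇒ 4 + 5 and 4 ⇒ 3 ⇒ 1 + 2. The C9=C10 bond is cut to deoxybenzoin 4 and aldehyde 5 (condensation), and the C8–C9 bond to aldehyde 1 and the benzylic Grignard reagent 2 (addition, then oxidation). Aldehyde 1 thus supplies both brominated rings: ring B with C8 here, ring A with K in step 7.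

## Alternatives that were turned down

Alternative 1: Ring B itself is disconnected (b1–b2, b2–b3, b4–b5, b5–b6) and grown last on a cyclopentene that already carries C7 to C10.
- Forward key step: irradiation of a diazomethyl ketone on the cyclopentene triggers a Wolff shift to a vinylketene, which adds ethoxyacetylene A2, ring-opens and electrocyclises (Danheiser benzannulation) to phenol A1. A1 is methyl 2-[(4-methoxyphenyl)(indan-1-yl)methyl]-3,5-dimethoxybenzoate whose indane ring B is the 6-ethoxy-4-hydroxy arene with b2 still unsubstituted; K would then be closed by acylation of b2 with the ring A ester.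
- For: the oxygen pattern of ring B is placed without regiochemical doubt, and b2 is left free and activated for the last acylation. All four stereocentres, C7 included, are set on an sp3 scaffold; on early, kinetic control of C7 this route is stronger than the chosen one.
- Against: the stereochemical problem is moved into a cyclopentene with three ring stereocentres and an exocyclic diarylmethine, at least as hard to make as the indane used here. C8 and C10 are allylic to the ketene and dienone intermediates and may epimerise. Four electron-rich arenes compete for the light. Two ring closures are spent where the chosen route needs one.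
- Comparison: the chosen strategy offers a ring B bought as a commercial arene and a seven-membered ring closed together with introduction of the last aryl group, at the price of a late equilibration at C7.

Alternative 2: The C9–C10 bond is cut.
- Forward key step: a diaryl hydrazone on b6 would be oxidised to the diazo compound, and a chiral dirhodium tetracarboxylate, Rh2(O2CR*)4, would insert the C10 carbene into a benzylic C9–H bond and close the five-membered ring. The product is the trans,trans ester A3, methyl 3-(3,5-dimethoxyphenyl)-4,6-dimethoxy-2-(4-methoxyphenyl)indane-1-carboxylate, whose ester carbon is C7.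
- For: C9 and C10 (and through them C8) are set by a catalyst. On absolute configuration this route is stronger than the chosen one, which resolves a racemate.
- Against: A3 contains neither ring A, nor K, nor the C7 aryl group. The ester must still be turned into a diarylmethine and K closed by acylation at b2, the position that competes with the C10 aryl ring for electrophiles, and C7 is again set last. Diazo compounds flanked by two electron-rich aryl groups are prone to azine formation and to attack on neighbouring methoxyarenes.
- Comparison: its key step builds only the five-membered ring, which the chosen route obtains from a simple Nazarov closure, and it leaves the difficult seven-membered ring to a longer endgame. The chosen route offers the hard ring in one step and accepts a resolution.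

Alternative 3: Only the C7–C8 bond is cut.
- Forward key step: a benzylic C8 bromide would be reduced by a single-electron donor to the C8 radical, which adds to the methide carbon C7 of a para-quinone methide on a2 and closes the seven-membered ring. The product is A4, the heptamethyl ether of a target analogue whose C7 aryl group is 3,5-di-tert-butyl-4-hydroxyphenyl.
- For: the most congested bond is formed by a radical, which is less sensitive to crowding than an enolate, under neutral conditions. C7 arrives as a methine, so no hydroxyl has to be removed; on this point it is stronger than the chosen route.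
- Against: the C8 bromide would have to be made by benzylic halogenation next to the tertiary, doubly benzylic C10–H, with no handle for selectivity. The quinone methide is stable only with the two tert-butyl groups, which must later be cut off by retro-Friedel–Crafts chemistry on a framework full of acid-labile benzylic positions. The a2–C7 bond has to be made beforehand in a separate sequence, and a seven-membered radical closure competes with simple reduction of the radical.
- Comparison: the chosen route uses the same kind of seco ketone but addresses C8 through its acidity, which the K carbonyl confers on C8 and not on C10. It forms both bonds to C7 in one flask and needs no auxiliary substituents on the C7 aryl group.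

Key step: step 9

Assumption: 6 is drawn as its E isomer; any Z isomer formed in step 3 is carried along, because the acid of step 4 interconverts the two before ring closure. Racemic compounds 7, 8 and 9 are drawn as the enantiomer that is carried forward.

## Route

Step 1
Reactants: 1 2-bromo-3,5-dimethoxybenzaldehyde; 2 (4-methoxybenzyl)magnesium chloride
Product: 3 rac-1-(2-bromo-3,5-dimethoxyphenyl)-2-(4-methoxyphenyl)ethan-1-ol
Conditions: THF, –78 to 0 °C; then aq NH4Cl
Reagents that add atoms: none
Why: Grignard 1,2-addition of a benzylic magnesium reagent to an aryl aldehyde forms the C8–C9 bond; the aryl bromide is inert to the benzylic Grignard reagent at this temperature.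

Step 2
Reactants: 3 rac-1-(2-bromo-3,5-dimethoxyphenyl)-2-(4-methoxyphenyl)ethan-1-ol
Product: 4 1-(2-bromo-3,5-dimethoxyphenyl)-2-(4-methoxyphenyl)ethan-1-one
Conditions: Dess–Martin periodinane, CH2Cl2, 0 °C to rt
Reagents that add atoms: none
Why: Dess–Martin oxidation of a secondary benzylic alcohol gives the deoxybenzoin under neutral conditions that leave the aryl bromide and the methyl ethers untouched.

Step 3
Reactants: 4 1-(2-bromo-3,5-dimethoxyphenyl)-2-(4-methoxyphenyl)ethan-1-one; 5 3,5-dimethoxybenzaldehyde
Product: 6 (E)-1-(2-bromo-3,5-dimethoxyphenyl)-3-(3,5-dimethoxyphenyl)-2-(4-methoxyphenyl)prop-2-en-1-one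
Conditions: piperidine (0.3 equiv), AcOH (0.3 equiv), toluene, reflux, Dean–Stark trap
Reagents that add atoms: none
Why: Knoevenagel-type aldol condensation: the methylene of 4 is activated by both the ketone and the aryl group, and removal of water drives formation of the C9=C10 bond.

Step 4
Reactants: 6 (E)-1-(2-bromo-3,5-dimethoxyphenyl)-3-(3,5-dimethoxyphenyl)-2-(4-methoxyphenyl)prop-2-en-1-one
Product: 7 rac-(2S,3S)-7-bromo-3-(3,5-dimethoxyphenyl)-4,6-dimethoxy-2-(4-methoxyphenyl)-2,3-dihydro-1H-inden-1-one (trans)
Conditions: BF3·OEt2 (3 equiv), ClCH2CH2Cl, 80 °C
Reagents that add atoms: none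
Why: Nazarov cyclisation of an aryl vinyl ketone: the Lewis-acid complex closes by 4π electrocyclisation onto b6, the only free ortho position and the one ortho and para to the methoxy groups, forming the b6–C10 bond. C9, α to the ketone, equilibrates through the enol to the trans isomer, which fixes the relative configuration of C9 and C10; the acyl group on ring B protects the bromine against acid-induced migration.

Step 5
Reactants: 7 rac-(2S,3S)-7-bromo-3-(3,5-dimethoxyphenyl)-4,6-dimethoxy-2-(4-methoxyphenyl)-2,3-dihydro-1H-inden-1-one
Product: 9 rac-(1S,2S)-4-bromo-1-(3,5-dimethoxyphenyl)-5,7-dimethoxy-2-(4-methoxyphenyl)-2,3-dihydro-1H-indene, via hydrazone 8 (not isolated)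
Conditions: N2H4·H2O (10 equiv), diethylene glycol, 130 °C; then KOH (5 equiv), 195 °C, under N2
Reagents that add atoms: none
Why: Wolff–Kishner reduction (Huang-Minlon procedure) converts C8=O into CH2 without a C8 cation, so C9 cannot be scrambled by elimination; any base-induced epimerisation is harmless at the racemic stage and leads to the stable trans isomer. The bromine has no ortho hydrogen, so no aryne can form.

Step 6
Reactants: 9 rac-(1S,2S)-4-bromo-1-(3,5-dimethoxyphenyl)-5,7-dimethoxy-2-(4-methoxyphenyl)-2,3-dihydro-1H-indene
Product: 10 (1S,2S)-4-bromo-1-(3,5-dimethoxyphenyl)-5,7-dimethoxy-2-(4-methoxyphenyl)-2,3-dihydro-1H-indene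
Conditions: preparative supercritical-fluid chromatography, amylose tris(3,5-dimethylphenylcarbamate) stationary phase, CO2/MeOH
Reagents that add atoms: none
Why: Resolution of a racemate by chromatography on a chiral stationary phase; in 9 neither C9 nor C10 has an acidifying neighbour, so the separated enantiomers are configurationally stable, and the bromine allows assignment of the (1S,2S) enantiomer by anomalous X-ray dispersion.

Step 7
Reactants: 10 (1S,2S)-4-bromo-1-(3,5-dimethoxyphenyl)-5,7-dimethoxy-2-(4-methoxyphenyl)-2,3-dihydro-1H-indene; 1 2-bromo-3,5-dimethoxybenzaldehyde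
Product: 12 (2-bromo-3,5-dimethoxyphenyl)[(1S,2S)-1-(3,5-dimethoxyphenyl)-5,7-dimethoxy-2-(4-methoxyphenyl)-2,3-dihydro-1H-inden-4-yl]methanol (both carbinol epimers), via aryllithium 11 (not isolated)
Conditions: t-BuLi (2.1 equiv), THF, –78 °C, 15 min; then 1 (1.2 equiv), –78 °C; aq NH4Cl
Reagents that add atoms: none
Why: Bromine–lithium exchange followed by 1,2-addition of the aryllithium to an aryl aldehyde forms the K–b2 bond; addition to the aldehyde is much faster than exchange with the bromide of 1. The new carbinol centre is oxidised away in the next step.

Step 8
Reactants: 12 (2-bromo-3,5-dimethoxyphenyl)[(1S,2S)-1-(3,5-dimethoxyphenyl)-5,7-dimethoxy-2-(4-methoxyphenyl)-2,3-dihydro-1H-inden-4-yl]methanol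
Product: 13 (2-bromo-3,5-dimethoxyphenyl)[(1S,2S)-1-(3,5-dimethoxyphenyl)-5,7-dimethoxy-2-(4-methoxyphenyl)-2,3-dihydro-1H-inden-4-yl]methanone
Conditions: Dess–Martin periodinane, CH2Cl2, rt
Reagents that add atoms: none
Why: Dess–Martin oxidation of a diaryl carbinol to the diaryl ketone K; there is no α-hydrogen and no other oxidisable group.

Step 9
Reactants: 13 (2-bromo-3,5-dimethoxyphenyl)[(1S,2S)-1-(3,5-dimethoxyphenyl)-5,7-dimethoxy-2-(4-methoxyphenyl)-2,3-dihydro-1H-inden-4-yl]methanone; 14 methyl 4-methoxybenzoate
Product: 18 tetracyclic C7 tertiary alcohol (8S,9R,10S; C7 epimers), via lithium dienolate 15 (not isolated), via aryllithium dienolate 16 (not isolated), via keto dienolate 17 (not isolated)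
Conditions: lithium 2,2,6,6-tetramethylpiperidide (LiTMP, 1.1 equiv), THF, –78 °C, 30 min; t-BuLi (3.1 equiv), –78 °C, 10 min; 14 (1.1 equiv), –78 to 0 °C; aq NH4Cl
Reagents that add atoms: none
Why: Proposed new method: LiTMP, bound to the K carbonyl oxygen, removes a C8 proton and gives the O-lithio ortho-quinodimethane dienolate 15, which also masks K against alkyllithium attack; t-BuLi then exchanges the a2 bromine to give 16, the extra equivalent returning the liberated amine to its lithium amide so that it cannot protonate the aryl anion. The aryllithium is the faster nucleophile and is acylated by 14 through addition–elimination to the keto dienolate 17, whose C8 terminus adds to the new C7 ketone in a 7-exo-trig vinylogous aldol that restores the aromaticity of ring B and closes the seven-membered ring; should the dienolate be acylated first, the aryllithium closes the same ring from the other end. The closest known reactions are lateral (ortho-benzylic) metalation of ortho-alkyl aryl ketones and benzamides with aldol trapping, and acylation of aryllithiums by esters; the new element is running both on one dianion so that a single ester carbon is stitched in between. The new C8 stereocentre is set by the C9 aryl group, which covers one face of the planar dienolate so that C7 arrives anti to it; the carbinol centre C7 is not controlled and need not be. The selectivities needed are C8 over C10 deprotonation, secured by precoordination of the amide to the K oxygen and by the vinylogous acidity that only C8 has, and exchange without carbonyl addition, secured by prior enolisation; chelation of the enolate lithium by the b3 methoxy group turns ring A toward C8 and places the two reacting termini on the same side.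

Step 10
Reactants: 18 tetracyclic C7 tertiary alcohol (8S,9R,10S; C7 epimers)
Product: 19 C7-deoxy tetracyclic ketone (8R,9S,10S; C7 epimers)
Conditions: Et3SiH (5 equiv), CF3CO2H (10 equiv), CH2Cl2, –20 to 0 °C
Reagents that add atoms: none
Why: Ionic hydrogenation: the acid ionises the tertiary, doubly benzylic C7 alcohol to a cation stabilised by the 4-methoxyphenyl group and by the ortho and para methoxy groups of ring A, and Et3SiH transfers hydride to it. The hindered diaryl ketone K is reduced far more slowly, and capture of the cation by the K oxygen would place an oxocarbenium ion at a bridgehead, which is not accessible.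

Step 11
Reactants: 19 C7-deoxy tetracyclic ketone (8R,9S,10S; C7 epimers)
Product: 20 (7S,8R,9S,10S)-octamethyl ether of the target
Conditions: t-BuOK (0.3 equiv), t-BuOH/THF (degassed), 50 °C; then AcOH
Reagents that add atoms: none
Why: Base-mediated epimerisation: C7–H and C8–H are reversibly removed as dienolates through K (via ring A and ring B), so both centres can settle in the arrangement in which neighbouring substituents alternate faces (H7 trans to H8, C8–C7 trans to the C9 aryl), expected to be the most stable. C9 and C10 have no acidifying group and are untouched.

Step 12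
Reactants: 20 (7S,8R,9S,10S)-octamethyl ether of the target
Product: 21 CNP0116600.1 (7S,8R,9S,10S)
Conditions: BBr3 (24 equiv), CH2Cl2, –78 °C to rt; then MeOH, H2O
Reagents that add atoms: none
Why: Lewis-acid cleavage of aryl methyl ethers: BBr3 coordinates each ether oxygen and bromide removes the methyl group, and hydrolysis releases the eight phenols. The four C–H stereocentres are not ionisable under these conditions.

## Compound list

1 | 2-bromo-3,5-dimethoxybenzaldehyde | O=Cc1cc(OC)cc(OC)c1Br | starting material
2 | (4-methoxybenzyl)magnesium chloride | COc1ccc(C[Mg]Cl)cc1 | starting material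
3 | rac-1-(2-bromo-3,5-dimethoxyphenyl)-2-(4-methoxyphenyl)ethan-1-ol | OC(Cc1ccc(OC)cc1)c1cc(OC)cc(OC)c1Br | intermediate
4 | 1-(2-bromo-3,5-dimethoxyphenyl)-2-(4-methoxyphenyl)ethan-1-one | O=C(Cc1ccc(OC)cc1)c1cc(OC)cc(OC)c1Br | intermediate
5 | 3,5-dimethoxybenzaldehyde | O=Cc1cc(OC)cc(OC)c1 | starting material
6 | (E)-1-(2-bromo-3,5-dimethoxyphenyl)-3-(3,5-dimethoxyphenyl)-2-(4-methoxyphenyl)prop-2-en-1-one | O=C(c1cc(OC)cc(OC)c1Br)/C(c1ccc(OC)cc1)=C/c1cc(OC)cc(OC)c1 | intermediate
7 | rac-(2S,3S)-7-bromo-3-(3,5-dimethoxyphenyl)-4,6-dimethoxy-2-(4-methoxyphenyl)-2,3-dihydro-1H-inden-1-one (racemic, trans) | Brc1c(OC)cc(OC)c2c1C(=O)[C@H](c1ccc(OC)cc1)[C@H]2c1cc(OC)cc(OC)c1 | intermediate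
8 | hydrazone of 7 (racemic, trans) | Brc1c(OC)cc(OC)c2c1C(=NN)[C@H](c1ccc(OC)cc1)[C@H]2c1cc(OC)cc(OC)c1 | intermediate (not isolated)
9 | rac-(1S,2S)-4-bromo-1-(3,5-dimethoxyphenyl)-5,7-dimethoxy-2-(4-methoxyphenyl)-2,3-dihydro-1H-indene (racemic, trans) | Brc1c(OC)cc(OC)c2c1C[C@H](c1ccc(OC)cc1)[C@H]2c1cc(OC)cc(OC)c1 | intermediate
10 | (1S,2S)-4-bromo-1-(3,5-dimethoxyphenyl)-5,7-dimethoxy-2-(4-methoxyphenyl)-2,3-dihydro-1H-indene (single enantiomer) | Brc1c(OC)cc(OC)c2c1C[C@H](c1ccc(OC)cc1)[C@H]2c1cc(OC)cc(OC)c1 | intermediate
11 | [(1S,2S)-1-(3,5-dimethoxyphenyl)-5,7-dimethoxy-2-(4-methoxyphenyl)-2,3-dihydro-1H-inden-4-yl]lithium | [Li]c1c(OC)cc(OC)c2c1C[C@H](c1ccc(OC)cc1)[C@H]2c1cc(OC)cc(OC)c1 | intermediate (not isolated)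
12 | (2-bromo-3,5-dimethoxyphenyl)[(1S,2S)-1-(3,5-dimethoxyphenyl)-5,7-dimethoxy-2-(4-methoxyphenyl)-2,3-dihydro-1H-inden-4-yl]methanol (carbinol epimers) | OC(c1cc(OC)cc(OC)c1Br)c1c(OC)cc(OC)c2c1C[C@H](c1ccc(OC)cc1)[C@H]2c1cc(OC)cc(OC)c1 | intermediate
13 | (2-bromo-3,5-dimethoxyphenyl)[(1S,2S)-1-(3,5-dimethoxyphenyl)-5,7-dimethoxy-2-(4-methoxyphenyl)-2,3-dihydro-1H-inden-4-yl]methanone (seco bromo diaryl ketone) | O=C(c1cc(OC)cc(OC)c1Br)c1c(OC)cc(OC)c2c1C[C@H](c1ccc(OC)cc1)[C@H]2c1cc(OC)cc(OC)c1 | intermediate
14 | methyl 4-methoxybenzoate | COC(=O)c1ccc(OC)cc1 | starting material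
15 | lithium dienolate of 13 (O-lithiated at K, C8=b1 double bond, ring B as ortho-quinodimethane; C9 and C10 as in 13) | [Li]OC(c1cc(OC)cc(OC)c1Br)=C1C(OC)=CC(OC)=C2C1=C[C@H](c1ccc(OC)cc1)[C@H]2c1cc(OC)cc(OC)c1 | intermediate (not isolated)
16 | aryllithium dienolate (15 with lithium in place of bromine on a2) | [Li]OC(c1cc(OC)cc(OC)c1[Li])=C1C(OC)=CC(OC)=C2C1=C[C@H](c1ccc(OC)cc1)[C@H]2c1cc(OC)cc(OC)c1 | intermediate (not isolated)
17 | keto dienolate (15 with a 4-methoxybenzoyl group in place of bromine on a2) | [Li]OC(c1cc(OC)cc(OC)c1C(=O)c1ccc(OC)cc1)=C1C(OC)=CC(OC)=C2C1=C[C@H](c1ccc(OC)cc1)[C@H]2c1cc(OC)cc(OC)c1 | intermediate (not isolated)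
18 | tetracyclic tertiary alcohol: octamethyl ether of the target carrying OH on C7 (C7 epimers; 8S,9R,10S, spatially as in the target, the letters at C8 and C9 differ only because the C7 oxygen changes the priorities) | O=C1c2cc(OC)cc(OC)c2C(O)(c2ccc(OC)cc2)[C@@H]2c3c1c(OC)cc(OC)c3[C@H](c1cc(OC)cc(OC)c1)[C@H]2c1ccc(OC)cc1 | intermediate
19 | C7-deoxy tetracyclic ketone: octamethyl ether of the target as C7 epimers (8R,9S,10S) | O=C1c2cc(OC)cc(OC)c2C(c2ccc(OC)cc2)[C@@H]2c3c1c(OC)cc(OC)c3[C@H](c1cc(OC)cc(OC)c1)[C@H]2c1ccc(OC)cc1 | intermediate
20 | (7S,8R,9S,10S)-octamethyl ether of the target | O=C1c2cc(OC)cc(OC)c2[C@H](c2ccc(OC)cc2)[C@@H]2c3c1c(OC)cc(OC)c3[C@H](c1cc(OC)cc(OC)c1)[C@H]2c1ccc(OC)cc1 | intermediate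
21 | CNP0116600.1, (7S,8R,9S,10S) | O=C1c2cc(O)cc(O)c2[C@H](c2ccc(O)cc2)[C@@H]2c3c1c(O)cc(O)c3[C@H](c1cc(O)cc(O)c1)[C@H]2c1ccc(O)cc1 | target

## Step count and least certain steps

Total: 12 steps. Longest linear sequence: 12 steps (1 to 21); 2, 5 and 14 enter as purchased reagents and 1 is used twice.

Step 9 (key step, proposed new method). The most likely failures are:
- incomplete or misdirected metalation, because K is twisted out of the plane of ring B by its two ortho neighbours, which lowers the kinetic acidity of C8–H; the bromine–lithium exchange may then meet a free ketone and end in intermolecular carbonyl addition;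
- proton return to the aryllithium from the amine or from C10–H;
- intermolecular double addition of two aryllithiums to one ester instead of the intramolecular aldol closure;
- consumption of the ester by the surplus lithium amide.

The fallback uses known reactions only, sets out from 1 and 10, and comes back at 18. Aldehyde 1 is converted with HC(OMe)3 and catalytic TsOH in MeOH into 2-bromo-1-(dimethoxymethyl)-3,5-dimethoxybenzene F1. Bromine–lithium exchange with n-BuLi at –78 °C and acylation of the aryllithium with ester 14 gives [2-(dimethoxymethyl)-4,6-dimethoxyphenyl](4-methoxyphenyl)methanone F2, and aqueous HCl in THF releases 3,5-dimethoxy-2-(4-methoxybenzoyl)benzaldehyde F3, so that the a2–C7 bond is made on a simple arene. Aryllithium 11, generated from 10 as in step 7, adds to the aldehyde group of F3 and gives [3,5-dimethoxy-2-(4-methoxybenzoyl)phenyl][(1S,2S)-1-(3,5-dimethoxyphenyl)-5,7-dimethoxy-2-(4-methoxyphenyl)-2,3-dihydro-1H-inden-4-yl]methanol F4. Dess–Martin oxidation gives [3,5-dimethoxy-2-(4-methoxybenzoyl)phenyl][(1S,2S)-1-(3,5-dimethoxyphenyl)-5,7-dimethoxy-2-(4-methoxyphenyl)-2,3-dihydro-1H-inden-4-yl]methanone F5. LiTMP then has to perform only the lateral deprotonation at C8, and the dienolate closes onto the C7 ketone (a lateral metalation–aldol reaction run on its own) to deliver 18.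

Step 10. The C7 cation may be captured by the C10 aryl ring, which sits on the same face of the five-membered ring as C7 (transannular Friedel–Crafts alkylation to a bridged skeleton), or hydride may also reduce K on prolonged exposure; both are losses of chemoselectivity at a long-lived stabilised cation. The fallback sets out from 18 and comes back at 19. Base-induced dehydration through the ring B dienolate (t-BuOK, t-BuOH, 60 °C; E1cB) gives the C7=C8 alkene of the octamethyl ether F6. Hydrogenation over Pd on carbon under H2 pressure then gives 19 as a mixture of C7 and C8 epimers, which step 11 equilibrates at both centres.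

Step 11. Equilibration may stall (slow deprotonation, again because K is twisted), may stop at a mixture if the all-trans isomer is not clearly the most stable one, or the dienolates may be oxidised by traces of air. The fallback sets out from 19, comes back at 20, and makes no new compound (F0). It replaces thermodynamic by kinetic control: stoichiometric deprotonation at C7 with LiTMP at –78 °C, then protonation of the ring A dienolate by a hindered phenol, so that the C7 configuration is decided by the direction of proton delivery and not by relative stability. The same sequence through the C8 dienolate offers the complementary correction.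

Step 5. Hot hydrazine and hydroxide may close the hydrazone nitrogen onto the neighbouring bromine-bearing carbon (intramolecular N-arylation), cleave methyl ethers or remove the bromine; these are side reactions of the harsh conditions and not of the reduction itself. The fallback sets out from 7 and comes back at 9. Ketone 7 is condensed with p-toluenesulfonyl hydrazide (MeOH, catalytic HCl, reflux) to the tosylhydrazone of 7 F7. Catecholborane reduces its C=N bond at 0 °C, and NaOAc·3H2O at reflux then expels sulfinate and N2 to give 9 without strong base or high temperature.

## Further compounds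

F1 | step 9 | 2-bromo-1-(dimethoxymethyl)-3,5-dimethoxybenzene | COC(OC)c1cc(OC)cc(OC)c1Br
F2 | step 9 | [2-(dimethoxymethyl)-4,6-dimethoxyphenyl](4-methoxyphenyl)methanone | COC(OC)c1cc(OC)cc(OC)c1C(=O)c1ccc(OC)cc1
F3 | step 9 | 3,5-dimethoxy-2-(4-methoxybenzoyl)benzaldehyde | O=Cc1cc(OC)cc(OC)c1C(=O)c1ccc(OC)cc1
F4 | step 9 | [3,5-dimethoxy-2-(4-methoxybenzoyl)phenyl][(1S,2S)-1-(3,5-dimethoxyphenyl)-5,7-dimethoxy-2-(4-methoxyphenyl)-2,3-dihydro-1H-inden-4-yl]methanol (carbinol epimers) | OC(c1cc(OC)cc(OC)c1C(=O)c1ccc(OC)cc1)c1c(OC)cc(OC)c2c1C[C@H](c1ccc(OC)cc1)[C@H]2c1cc(OC)cc(OC)c1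
F5 | step 9 | [3,5-dimethoxy-2-(4-methoxybenzoyl)phenyl][(1S,2S)-1-(3,5-dimethoxyphenyl)-5,7-dimethoxy-2-(4-methoxyphenyl)-2,3-dihydro-1H-inden-4-yl]methanone | O=C(c1cc(OC)cc(OC)c1C(=O)c1ccc(OC)cc1)c1c(OC)cc(OC)c2c1C[C@H](c1ccc(OC)cc1)[C@H]2c1cc(OC)cc(OC)c1
F6 | step 10 | C7=C8 alkene of the octamethyl ether (9S,10S) | O=C1c2cc(OC)cc(OC)c2C(c2ccc(OC)cc2)=C2c3c1c(OC)cc(OC)c3[C@H](c1cc(OC)cc(OC)c1)[C@H]2c1ccc(OC)cc1
F0 | step 11 | none | none
F7 | step 5 | tosylhydrazone of 7 (racemic, trans) | Brc1c(OC)cc(OC)c2c1C(=NNS(=O)(=O)c1ccc(C)cc1)[C@H](c1ccc(OC)cc1)[C@H]2c1cc(OC)cc(OC)c1
A1 | alternative 1 | methyl 2-[(4-methoxyphenyl)(indan-1-yl)methyl]-3,5-dimethoxybenzoate with a 6-ethoxy-4-hydroxy-3-(3,5-dimethoxyphenyl)-2-(4-methoxyphenyl)indane, C7 to C10 as in the target | COC(=O)c1cc(OC)cc(OC)c1[C@H](c1ccc(OC)cc1)[C@@H]1c2cc(OCC)cc(O)c2[C@H](c2cc(OC)cc(OC)c2)[C@H]1c1ccc(OC)cc1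
A2 | alternative 1 | ethoxyacetylene | CCOC#C
A3 | alternative 2 | methyl 3-(3,5-dimethoxyphenyl)-4,6-dimethoxy-2-(4-methoxyphenyl)indane-1-carboxylate, trans,trans, C8 to C10 as in the target | COC(=O)[C@@H]1c2cc(OC)cc(OC)c2[C@H](c2cc(OC)cc(OC)c2)[C@H]1c1ccc(OC)cc1
A4 | alternative 3 | heptamethyl ether of the target analogue with 3,5-di-tert-butyl-4-hydroxyphenyl on C7 | O=C1c2cc(OC)cc(OC)c2[C@H](c2cc(C(C)(C)C)c(O)c(C(C)(C)C)c2)[C@@H]2c3c1c(OC)cc(OC)c3[C@H](c1cc(OC)cc(OC)c1)[C@H]2c1ccc(OC)cc1
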